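The constants are assumed; no experiment stands behind them.

When I carry a recipe over from a neighbouring batch, I want a count that travels with it, and for these ways of running one charge I have such a count.

all flasks: J 0.40 mM

| charge | D | remark | time |
|---|---|---|---|
| epsilon | 0.20 M | a single well-mixed tank run continuously and read at steady state, 12 s in it on average |  |
| beta | 0.20 M | everything together in a closed stirred flask, run for 12 s | 12 s |
| alpha | 0.20 M (fed, over 12.0 s) | all but D at the start; D goes in evenly over 12.0 s, the run ends at 12 s | 12 s |

- the set-up with the highest amount of L at the outlet or at the end, in percent of the D put in ("none" if the first two lie within 2 percentage points) (epsilon / beta / alpha / none)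
- amount of L at the outlet or at the end, in percent of the D put in, epsilon
- amount of L at the outlet or at the end, in percent of the D put in, beta
- amount of L at the outlet or at the end, in percent of the D put in, alpha

- in percentages every species weighs as the D in it: one D2 counts as two
- a step written with two of one species runs at k times the square of its concentration and takes two of it each time
- the stated concentrations are those of everything mixed, before any reaction; amounts are the same in each set-up
- the feed brings no volume worth counting
- run time (beta): 12 s

D becomes L in a first-order step with 0.187 s⁻¹. J turns L towards Q with 24.8 M⁻¹ s⁻¹ and an equilibrium constant of 41.5, and pairs of D are lost with 0.0220 M⁻¹ s⁻¹.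

I ask first for the end state: at equilibrium hardly any of the L and Q together is L. But the approach is slow, because with J at 0.40 mM the forward half-life of L is 69.9 s, longer than the run of 12 s. This is kinetic control, so I turn to how far D has gone.

I count the lives of D: its first-order rate constant times the time, 2.24. The charge does not enter this count. The bench rule says that each D gone is an L made, and the lives give what each vessel leaves of D:

| Set-up | D left | L by the rule |
|---|---|---|
| epsilon | 30.8 % | 69.2 % |
| beta | 10.6 % | 89.4 % |
| alpha | 39.8 % | 60.2 % |

The rule stops where the losses begin to count, and I find that border with two ratios to the first-order constant. The drain through J gives 0.0530, and the loss of pairs at the full charge gives 0.0471. Neither is nil, so I take the last column as ceilings and commit to beta, whose lead of 20 percentage points is wider than the margin.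

The forecast names beta, with L at 61.2 % in epsilon, 80.8 % in beta and 57.1 % in alpha, and says “The closed flask gets the furthest”. The simulation gives beta, with L at 61.2 %, 80.8 % and 57.1 % in the same order, and beta stands 8.6 points under my ceiling.

    D → L (k1 = 0.187 s⁻¹)
    J + L ⇌ J + Q (K2 = 41.5, k2 = 24.8 M⁻¹ s⁻¹)
    2 D → D2 (k3 = 0.0220 M⁻¹ s⁻¹)

In flask beta the half-life of D by its first step alone, 3.7 s, is shorter than the time of 12 s, while the forward half-life of L by the J step alone, 70 s, is longer. At 12.0 s L there stands at 80.8 % with Q at 6.72 %, and at 120 s L is down to 32.1 %. In flask alpha, with 2.24 lives, D reads 39 % against my 39.8 %. The neighbour, flask alpha with 0.34 M of D, has the same lives, and at 12.0 s it holds, in percent of its own charge, D at 39 % and L at 56.8 %.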